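## Analysis of the target

The target 20 is a 3,4-dihydro-2H-pyran (ring atoms O1, C2, C3, C4, C5, C6). Its C5=C6–O1 enol ether is conjugated with the C5 methyl ester. C2 carries a methyl group, C3 a formyl group (C7), and C4 a CH2–C(=O)O chain (C8, C9) esterified with the primary hydroxyl of hydroxytyrosol.

The three contiguous stereocentres are (2S,3S,4S): methyl and formyl are cis, formyl and the C4 chain are trans. In the half-chair this places the methyl equatorial, the formyl axial and the C4 chain pseudoaxial.

The unit O1–C2–C3–C7(=O) is a β-alkoxy aldehyde. Enolisation towards C3 epimerises that centre and can expel O1 from C2 (retro-oxa-Michael). C2 and C3 are therefore stereochemically labile in the target itself and cannot be held by kinetic control. Only C4 is robust.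

Other sensitive groups are the catechol (oxidation, competing nucleophile), two different esters that must be told apart, and the aldehyde.

The real problem is thus one stereocentre, C4, carrying three arms at three oxidation patterns (C8–C9 ester; C5(CO2Me)=C6–O; C3(C7)=C2), to be assembled without long protecting-group traffic.

Two features of the structure invite the strategy:
- Read backwards, the β-alkoxy aldehyde is the oxa-Michael adduct of the C6 enol oxygen O1 to a C2=C3 ethylidene aldehyde.
- The atoms O1–C6=C5–C4–C8–C9(=O) are exactly those of a 3,4-dihydropyran-2-one, if C9 is bonded to O1 instead of to the side-chain oxygen.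

## Retrosynthetic reasoning

**O1–C2 (and the C3–H bond).** Target 20 is cut first here. The retro-oxa-Michael step leads through acetonide 19 to seco enal–enol 18, in which C2=C3 is an ethylidene group on an α,β-unsaturated aldehyde and O1 is the enol oxygen of a β-formyl ester. This bond is chosen because it is the one that breaks by itself in the target. C2 and C3 are set reversibly in any case, so they are left to the last step and to thermodynamics. The precursor has one stereocentre instead of three and no ring. Forward, the enol oxygen has to close 6-endo onto C2 and C3 has to be protonated.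

**C7 mask.** 18 is too reactive to be carried and is traced to 17, in which C7 is a dimethyl acetal. The acetal turns the ethylidene aldehyde into a plain trisubstituted alkene (no Michael acceptor, no acidic γ-hydrogen) for all earlier steps. It is lost under the same acid that frees the catechol, so unmasking is the trigger of the ring closure.

**C9–O(side chain), reconnected as C9–O1.** In 17 the side-chain ester bond is cut and C9 is joined to O1 instead. This gives enol lactone 16 and alcohol 13. The six-membered lactone is not part of 20. It is made on purpose: it holds the β-formyl ester as a stable enol ester, tells the two ester carbonyls apart, and stores the acylating power needed for 13. Forward, 13 opens the lactone by acyl transfer, which forms the side-chain ester and releases the enol in one step. 13 comes from 12 by ketalisation.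

**C4–C5 and C9–O1.** 16 is cut into dienal 8 and β-formyl ester 14. Forward, the carbon of 14 adds to the β-carbon of 8 at the acyl azolium oxidation level (15), and the enol oxygen then lactonises. This is where C4, the only centre that needs control, is set by a chiral carbene catalyst. The two fragments have no stereocentre. 14 is freed from its sodium enolate 11, the crossed Claisen product of 9 and 10.

**Future C3–C4 bond of 20.** 8 is cut between the ethylidene carbon and the enal β-carbon into vinyl bromide 4 (used as vinyllithium 6) and vinylogous formamide 5, which delivers the three-carbon enal unit through adduct 7. 4 is the acetal of 3, which comes from 1 by bromination and loss of HBr through 2. C2, C3, C7 and the C2 methyl of 20 are thus the four carbons of 1.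

## Alternatives that were turned down

**Alternative 1:** the textbook cut, the side-chain ester C9–O bond, giving elenolic acid A1 and 12. The forward key step is a carbodiimide or Mitsunobu esterification. It was turned down because it solves nothing: A1 still holds the ring and all three stereocentres, so the whole problem is only postponed. A1 is also a free acid next to a base-sensitive β-alkoxy aldehyde. The cut is kept only as a fallback end game.

**Alternative 2:** a hetero-Diels–Alder cut of O1–C2 and C3–C4. The 1-oxadiene A2 (C6=O, C5=C4) would react with a C2=C3 dienophile at the oxidation level of 1. It was turned down on polarity and stability grounds: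
- O1 must bond to the dienophile carbon that carries only a methyl, and C4 to the carbon that carries the formyl group.
- An electron-rich enol ether would place its alkoxy carbon on O1 and give a C2 acetal with the wrong substitution.
- With 1 itself, both partners are electron-poor.
- A2 has acidic hydrogens between alkene and ester and would tautomerise or polymerise.
- Any cis/trans information bought with the dienophile geometry would be lost again by the lability of C2 and C3.
- C4 would still need a chiral Lewis acid.

**Alternative 3:** a [3,3] cut of C4–C5 with migration of O1. Allyl vinyl ether A3 would come from allylic alcohol A4 and methyl propiolate A5. The forward key step is a thermal Claisen rearrangement that forms C4–C5, transfers the carbinol configuration of C2 to C4 and leaves the ethylidene group; acid then closes the ring as in the chosen route. The cascade is attractive, but it was turned down because the precursor costs more than the key step wins: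
- A4 is a (Z)-trisubstituted allylic alcohol with a dimethoxymethyl group on the central carbon and a skipped, base-labile ester; it needs a long, geometry-defined synthesis.
- The ester on the vinyl terminus retards the rearrangement, so high temperature is needed.
- Allylic strain between the acetal and the carbinol methyl makes the chair preference, and hence the chirality transfer, uncertain.

Key step: step 8

Remark (assumption on the chemistry): the (5aS,10bR) triazolium salt in step 6 is assumed to deliver C5 to the Si face of the enal β-carbon, giving (S)-16. If the lactone proves to be the (R)-enantiomer, the commercial (5aR,10bS) antipode is used and nothing else changes.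

## Route

Step 1
Reactants: 1 (E)-but-2-enal (crotonaldehyde)
Product: 3 (Z)-2-bromobut-2-enal, via 2,3-dibromobutanal 2 (not isolated)
Conditions: Br2 (1.0 equiv), CH2Cl2, −10 °C; then Et3N (1.1 equiv), 0 °C → 20 °C
Reagents that add atoms: bromine, BrBr
Why: Anti addition of bromine to the enal followed by E1cB loss of HBr through the acidic α-hydrogen should give the α-bromo enal; the isomer with CHO trans to CH3 is the stable one.

Step 2
Reactants: 3 (Z)-2-bromobut-2-enal
Product: 4 (Z)-2-bromo-1,1-dimethoxybut-2-ene
Conditions: HC(OMe)3 (1.5 equiv), p-toluenesulfonic acid monohydrate (1 mol %), MeOH, 0 °C → 20 °C; NaHCO3 quench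
Reagents that add atoms: trimethyl orthoformate, COC(OC)OC
Why: Acid-catalysed acetalisation with the orthoformate as water scavenger; the acetal masks the future C7 formyl group and makes halogen–lithium exchange possible.

Step 3
Reactants: 4 (Z)-2-bromo-1,1-dimethoxybut-2-ene; 5 (E)-3-(dimethylamino)prop-2-enal
Product: 8 (2E,4E)-4-(dimethoxymethyl)hexa-2,4-dienal, via vinyllithium 6 (not isolated), via lithium aminoallyl alkoxide 7 (not isolated)
Conditions: t-BuLi (2.05 equiv), Et2O, −78 °C; 5 (1.2 equiv), THF, −78 → −20 °C; aq. NH4Cl, then AcOH/NaOAc buffer (pH 5), 0 °C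
Reagents that add atoms: water, O
Why: Bromine–lithium exchange proceeds with retention, and 6 adds 1,2 to the vinylogous formamide; mildly acidic work-up expels hydroxide and dimethylamine (vinylogous formylation) to give the (2E)-enal, while the dimethyl acetal survives pH 5.

Step 4
Reactants: 9 methyl acetate; 10 methyl formate
Product: 11 sodium (E)-3-methoxy-3-oxoprop-1-en-1-olate
Conditions: NaH (1.0 equiv), Et2O, MeOH (cat.), 0 °C → 20 °C; filtration of the precipitate
Reagents that add atoms: sodium hydride, [Na+].[H-]
Why: Crossed Claisen condensation; methyl formate cannot enolise, and precipitation of the sodium enolate drives the equilibrium and gives a storable form of the otherwise unstable β-formyl ester.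

Step 5
Reactants: 12 hydroxytyrosol
Product: 13 2-(2,2-dimethyl-1,3-benzodioxol-5-yl)ethanol
Conditions: 2,2-dimethoxypropane (3 equiv), camphor-10-sulfonic acid (5 mol %), toluene, 80 °C, MeOH distilled off; then 5 % aq. citric acid wash, 20 °C
Reagents that add atoms: 2,2-dimethoxypropane, COC(C)(C)OC
Why: Ketalisation closes the five-membered benzodioxole on the catechol; any ketal formed at the primary hydroxyl is acyclic and far more labile, so the mild acid wash frees that hydroxyl only.

Step 6
Reactants: 8 (2E,4E)-4-(dimethoxymethyl)hexa-2,4-dienal; 11 sodium (E)-3-methoxy-3-oxoprop-1-en-1-olate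
Product: 16 methyl (4S)-4-[(2E)-1,1-dimethoxybut-2-en-2-yl]-2-oxo-3,4-dihydro-2H-pyran-5-carboxylate, via methyl 3-oxopropanoate 14 (not isolated), via dienoyl azolium 15 (not isolated)
Conditions: 11 (1.5 equiv), AcOH (1.5 equiv), (5aS,10bR)-2-mesityl-5a,10b-dihydro-4H,6H-indeno[2,1-b][1,2,4]triazolo[4,3-d][1,4]oxazin-2-ium chloride (10 mol %), i-Pr2NEt (20 mol %), 3,3',5,5'-tetra-tert-butyl-4,4'-diphenoquinone (1.2 equiv), 4 Å MS, THF, 0 °C → 20 °C
Reagents that add atoms: none
Why: This is the carbene-catalysed oxidative Michael addition–lactonisation of an enal with a 1,3-dicarbonyl compound: the carbene adds to the aldehyde of 8, the quinone oxidises the adduct to acyl azolium 15, the carbon of 14 (freed from 11 by AcOH) adds to the β-carbon, and the enol oxygen acylates to close the enol lactone and release the carbene. The aminoindanol backbone shields one face of the acyl azolium, so that C5 should be delivered to the Si face of the future C4 and give (S)-16; the acetal and the trisubstituted alkene are inert.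

Step 7
Reactants: 16 methyl (4S)-4-[(2E)-1,1-dimethoxybut-2-en-2-yl]-2-oxo-3,4-dihydro-2H-pyran-5-carboxylate; 13 2-(2,2-dimethyl-1,3-benzodioxol-5-yl)ethanol
Product: 17 2-(2,2-dimethyl-1,3-benzodioxol-5-yl)ethyl (3S,4E)-4-(dimethoxymethyl)-3-(3-hydroxy-1-methoxy-1-oxoprop-2-en-2-yl)hex-4-enoate (enol form of the β-formyl ester)
Conditions: 13 (1.1 equiv), 4-(dimethylamino)pyridine (10 mol %), CH2Cl2, 0 °C → 20 °C; used crude
Reagents that add atoms: none
Why: The enol lactone is an activated ester whose leaving group is the stabilised enol of a β-formyl ester, so nucleophilic catalysis should transfer the acyl group to the primary alcohol, forming the side-chain ester and freeing the C6 enol at once. C4 has no acidic hydrogen under these conditions and keeps its configuration.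

Step 8
Reactants: 17 2-(2,2-dimethyl-1,3-benzodioxol-5-yl)ethyl (3S,4E)-4-(dimethoxymethyl)-3-(3-hydroxy-1-methoxy-1-oxoprop-2-en-2-yl)hex-4-enoate
Product: 20 methyl (2S,3S,4S)-4-{2-[2-(3,4-dihydroxyphenyl)ethoxy]-2-oxoethyl}-3-formyl-2-methyl-3,4-dihydro-2H-pyran-5-carboxylate, via seco enal–enol 18 (not isolated), via acetonide-protected dihydropyran 19 (not isolated)
Conditions: CF3CO2H/H2O (9:1), argon, 0 → 20 °C; evaporation with toluene; EtOAc/pH 7 phosphate buffer, 20 °C; SiO2
Reagents that add atoms: water, O
Why: Aqueous acid first hydrolyses the dimethyl acetal of 17, which unmasks the 2-ethylidene aldehyde and gives seco enal–enol 18 (in reversible equilibrium with the six-membered hemiacetal formed by the enol oxygen and C7). The C6 enol oxygen then adds to C2, the β-carbon of the protonated enal, and the resulting dienol is protonated at C3; this intramolecular oxa-Michael addition is the reaction by which ring-opened secoiridoid aglycones of the olive family re-close, and that is the closest known precedent. The ring closes in the 6-endo-trig mode (C2 and C3 both become ring atoms); attack through C5 would give a four-membered ring and does not compete. C4 is the only fixed stereocentre: allylic strain with the coplanar C5 ester holds its CH2CO2R chain pseudoaxial in the half-chair, so O1 adds to the face of C2 that leaves the methyl equatorial and anti to that chain (C2 = S). C3 is set by protonation and, being α to the aldehyde, settles by enolisation into the axial position anti to the C4 chain, where it meets no syn-axial substituent because O1 and C5 carry none (C3 = S). Both new centres are reversible (retro-oxa-Michael and enolisation), so the step needs thermodynamic and not kinetic selectivity for the (2S,3S) isomer over the all-equatorial (2R,3S) isomer, and the pseudoaxial preference at C4 is what should secure it. The same acid then cleaves the catechol acetonide of 19 (more slowly than the acetal), so one operation should deliver 20.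

## Compound list

1 | (E)-but-2-enal (crotonaldehyde) | C/C=C/C=O | starting material
2 | (2RS,3SR)-2,3-dibromobutanal (racemic, one enantiomer drawn) | C[C@H](Br)[C@H](Br)C=O | intermediate (not isolated)
3 | (Z)-2-bromobut-2-enal | C/C=C(\Br)C=O | intermediate
4 | (Z)-2-bromo-1,1-dimethoxybut-2-ene | C/C=C(\Br)C(OC)OC | intermediate
5 | (E)-3-(dimethylamino)prop-2-enal | CN(C)/C=C/C=O | starting material
6 | (1,1-dimethoxybut-2-en-2-yl)lithium, Li cis to CH3 | C/C=C(\[Li])C(OC)OC | intermediate (not isolated)
7 | lithium (1E,4E)-4-(dimethoxymethyl)-1-(dimethylamino)hexa-1,4-dien-3-olate | C/C=C(/C(OC)OC)C([O-])/C=C/N(C)C.[Li+] | intermediate (not isolated)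
8 | (2E,4E)-4-(dimethoxymethyl)hexa-2,4-dienal | C/C=C(/C(OC)OC)\C=C\C=O | intermediate
9 | methyl acetate | CC(=O)OC | starting material
10 | methyl formate | COC=O | starting material
11 | sodium (E)-3-methoxy-3-oxoprop-1-en-1-olate | [Na+].[O-]/C=C/C(=O)OC | intermediate
12 | hydroxytyrosol, 4-(2-hydroxyethyl)benzene-1,2-diol | OCCc1ccc(O)c(O)c1 | starting material
13 | 2-(2,2-dimethyl-1,3-benzodioxol-5-yl)ethanol | CC1(C)Oc2ccc(CCO)cc2O1 | intermediate
14 | methyl 3-oxopropanoate (in equilibrium with its enol) | COC(=O)CC=O | intermediate (not isolated)
15 | (5aS,10bR)-1-[(2E,4E)-4-(dimethoxymethyl)hexa-2,4-dienoyl]-2-mesityl-5a,10b-dihydro-4H,6H-indeno[2,1-b][1,2,4]triazolo[4,3-d][1,4]oxazin-2-ium chloride (acyl azolium) | C/C=C(/C(OC)OC)\C=C\C(=O)c1[n+](-c2c(C)cc(C)cc2C)nc2CO[C@H]3Cc4ccccc4[C@H]3n12.[Cl-] | intermediate (not isolated)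
16 | methyl (4S)-4-[(2E)-1,1-dimethoxybut-2-en-2-yl]-2-oxo-3,4-dihydro-2H-pyran-5-carboxylate | C/C=C(/C(OC)OC)[C@@H]1CC(=O)OC=C1C(=O)OC | intermediate
17 | 2-(2,2-dimethyl-1,3-benzodioxol-5-yl)ethyl (3S,4E)-4-(dimethoxymethyl)-3-(3-hydroxy-1-methoxy-1-oxoprop-2-en-2-yl)hex-4-enoate | C/C=C(/C(OC)OC)[C@@H](C(=CO)C(=O)OC)CC(=O)OCCc1ccc2OC(C)(C)Oc2c1 | intermediate
18 | 2-(2,2-dimethyl-1,3-benzodioxol-5-yl)ethyl (3S,4E)-4-formyl-3-(3-hydroxy-1-methoxy-1-oxoprop-2-en-2-yl)hex-4-enoate | C/C=C(/C=O)[C@@H](C(=CO)C(=O)OC)CC(=O)OCCc1ccc2OC(C)(C)Oc2c1 | intermediate (not isolated)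
19 | methyl (2S,3S,4S)-4-{2-[2-(2,2-dimethyl-1,3-benzodioxol-5-yl)ethoxy]-2-oxoethyl}-3-formyl-2-methyl-3,4-dihydro-2H-pyran-5-carboxylate | COC(=O)C1=CO[C@@H](C)[C@@H](C=O)[C@@H]1CC(=O)OCCc1ccc2OC(C)(C)Oc2c1 | intermediate (not isolated)
20 | methyl (2S,3S,4S)-4-{2-[2-(3,4-dihydroxyphenyl)ethoxy]-2-oxoethyl}-3-formyl-2-methyl-3,4-dihydro-2H-pyran-5-carboxylate | COC(=O)C1=CO[C@@H](C)[C@@H](C=O)[C@@H]1CC(=O)OCCc1ccc(O)c(O)c1 | target

## Step count and risk

Total: 8 steps. Longest linear sequence: 6 steps (steps 1, 2, 3, 6, 7, 8); steps 4 and 5 are one-step side branches.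

**Step 8 (key step).** The most likely failure is incomplete thermodynamic funnelling. Ring closure on the other face of C2 may persist if the two half-chairs are closer in energy than argued. The slow acetonide cleavage in strong acid also gives the aldehyde time to react with the liberated, electron-rich catechol.
Fallback, from 16 to 20, with the ester formed last:
- 16 is opened with LiOH (THF/H2O, 0 °C) and acidified to the seco acid (3S,4E)-4-(dimethoxymethyl)-3-(3-hydroxy-1-methoxy-1-oxoprop-2-en-2-yl)hex-4-enoic acid F1.
- Aqueous HCl/THF hydrolyses the acetal to the enal acid (3S,4E)-4-formyl-3-(3-hydroxy-1-methoxy-1-oxoprop-2-en-2-yl)hex-4-enoic acid F2 (not isolated), which closes to (2S,3S,4S)-elenolic acid F3.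
- F3 has no catechol and no acetonide. It should allow enrichment of the wanted diastereomer by crystallisation under equilibrating conditions.
- F3 is then esterified with unprotected 12 under Mitsunobu conditions (PPh3, diisopropyl azodicarboxylate, THF, 0 °C), which activate only the primary alcohol, to give 20.

**Step 6.** The carbene may add to the formyl tautomer of 14, and the quinone would then oxidise the donor instead of 8. A background addition outside the catalyst pocket could erode facial selectivity at C4, and attack at the ethylidene terminus (1,6) is possible.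
Fallback, from 8 to 16, which removes the oxidant from the annulation:
- 8 is oxidised (NaClO2, NaH2PO4, 2-methylbut-2-ene, t-BuOH/H2O, 0 °C) to (2E,4E)-4-(dimethoxymethyl)hexa-2,4-dienoic acid F4.
- F4 is converted in situ (t-BuCOCl, i-Pr2NEt, CH2Cl2) into its mixed pivalic anhydride F5.
- An isothiourea Lewis base (HyperBTM, the enantiomer that gives the (S)-lactone) turns F5 into an α,β-unsaturated acyl ammonium ion, which undergoes Michael addition–lactonisation with 14 to give 16.

**Step 3.** The α-lithio acetal 6 may lose methoxide by β-elimination, or lose its alkene geometry before it is trapped. The acetal may also hydrolyse while dimethylamine is eliminated.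
Fallback, from 4 to 8, with no organolithium: a Heck reaction of 4 with acrolein (Pd(OAc)2, Bu4NCl, NaHCO3, DMF, 50 °C) gives 8 directly and makes no new compound (F0).

**Step 7.** The alcohol may attack C6 of the β-acyloxyacrylate (addition–elimination, vinyl transfer) instead of the acyl carbon. The acidic enol of the product may also protonate the catalyst and stall the reaction.
Fallback, from 16 to 20, through an acyl-enzyme that can only transfer the acyl group and needs no catechol protection (step 5 is then not needed):
- 16 and unprotected 12 are treated with immobilised Candida antarctica lipase B (t-BuOMe, 40 °C) to give 2-(3,4-dihydroxyphenyl)ethyl (3S,4E)-4-(dimethoxymethyl)-3-(3-hydroxy-1-methoxy-1-oxoprop-2-en-2-yl)hex-4-enoate F6.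
- Dilute aqueous HCl in THF converts F6, through the seco enal–enol 2-(3,4-dihydroxyphenyl)ethyl (3S,4E)-4-formyl-3-(3-hydroxy-1-methoxy-1-oxoprop-2-en-2-yl)hex-4-enoate F7 (not isolated), into 20 by the ring closure of step 8.

## Further compounds

F1 | step 8 | (3S,4E)-4-(dimethoxymethyl)-3-(3-hydroxy-1-methoxy-1-oxoprop-2-en-2-yl)hex-4-enoic acid | C/C=C(/C(OC)OC)[C@@H](C(=CO)C(=O)OC)CC(=O)O
F2 | step 8 | (3S,4E)-4-formyl-3-(3-hydroxy-1-methoxy-1-oxoprop-2-en-2-yl)hex-4-enoic acid | C/C=C(/C=O)[C@@H](C(=CO)C(=O)OC)CC(=O)O
F3 | step 8 | (2S,3S,4S)-elenolic acid, 2-[(2S,3S,4S)-3-formyl-5-(methoxycarbonyl)-2-methyl-3,4-dihydro-2H-pyran-4-yl]acetic acid | COC(=O)C1=CO[C@@H](C)[C@@H](C=O)[C@@H]1CC(=O)O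
F4 | step 6 | (2E,4E)-4-(dimethoxymethyl)hexa-2,4-dienoic acid | C/C=C(/C(OC)OC)\C=C\C(=O)O
F5 | step 6 | (2E,4E)-4-(dimethoxymethyl)hexa-2,4-dienoic pivalic anhydride | C/C=C(/C(OC)OC)\C=C\C(=O)OC(=O)C(C)(C)C
F0 | step 3 | none | none
F6 | step 7 | 2-(3,4-dihydroxyphenyl)ethyl (3S,4E)-4-(dimethoxymethyl)-3-(3-hydroxy-1-methoxy-1-oxoprop-2-en-2-yl)hex-4-enoate | C/C=C(/C(OC)OC)[C@@H](C(=CO)C(=O)OC)CC(=O)OCCc1ccc(O)c(O)c1
F7 | step 7 | 2-(3,4-dihydroxyphenyl)ethyl (3S,4E)-4-formyl-3-(3-hydroxy-1-methoxy-1-oxoprop-2-en-2-yl)hex-4-enoate | C/C=C(/C=O)[C@@H](C(=CO)C(=O)OC)CC(=O)OCCc1ccc(O)c(O)c1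
A1 | alternative 1 | (2S,3S,4S)-elenolic acid | COC(=O)C1=CO[C@@H](C)[C@@H](C=O)[C@@H]1CC(=O)O
A2 | alternative 2 | 1-[2-(2,2-dimethyl-1,3-benzodioxol-5-yl)ethyl] 5-methyl (3E)-4-formylpent-3-enedioate | COC(=O)/C(C=O)=C/CC(=O)OCCc1ccc2OC(C)(C)Oc2c1
A3 | alternative 3 | 2-(2,2-dimethyl-1,3-benzodioxol-5-yl)ethyl (3Z,5R)-4-(dimethoxymethyl)-5-{[(1E)-3-methoxy-3-oxoprop-1-en-1-yl]oxy}hex-3-enoate | C[C@@H](O/C=C/C(=O)OC)/C(C(OC)OC)=C/CC(=O)OCCc1ccc2OC(C)(C)Oc2c1
A4 | alternative 3 | 2-(2,2-dimethyl-1,3-benzodioxol-5-yl)ethyl (3Z,5R)-4-(dimethoxymethyl)-5-hydroxyhex-3-enoate | C[C@@H](O)/C(C(OC)OC)=C/CC(=O)OCCc1ccc2OC(C)(C)Oc2c1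
A5 | alternative 3 | methyl propiolate | C#CC(=O)OC
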